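(The numbers in the tables are simulated on assumed constants, noise included.)

**The small charge.** A small charge of reagent, 0.140 M against 0.500 M of starting material in the south-west run, makes reagent the limiting reagent. You want to know how far target stands below the 28.0% of the starting material that this charge allows at 18 min.

| flask | starting material | reagent | target | time |
|---|---|---|---|---|
| south-east | 0.500 M | 0.500 M |  |  |
| east | 0.250 M | 0.500 M |  |  |
| north-west | 0.500 M | 0.500 M | 0.250 M |  |
| south | 0.500 M | 0.250 M |  |  |
| south-west | 0.500 M | 0.140 M |  | 18 min |

- south-east run (time / min: [target] / M): 3.0: 0.039; 6.0: 0.076; 9.0: 0.116; 12: 0.137; 15: 0.147; 18: 0.141
- east run (time / min: [target] / M): 3.0: 0.035; 6.0: 0.057; 9.0: 0.072; 12: 0.085; 15: 0.067; 18: 0.063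
- north-west run (time / min: [target] / M): 3.0: 0.187; 6.0: 0.205; 9.0: 0.205; 12: 0.211; 15: 0.206; 18: 0.213
- south run (time / min: [target] / M): 3.0: 0.019; 6.0: 0.053; 9.0: 0.078; 12: 0.086; 15: 0.092; 18: 0.119

(readings scatter by 0.007 M)

- apparent order in [starting material] of the starting rate, round the charge of the south-east run (the rate where two percent of its starting material have turned into target) (one fixed amount of target, the same in the runs compared)
- apparent order in [reagent] of the starting rate, round the charge of the south-east run (the rate where two percent of its starting material have turned into target)
- target in the south-west run at 18 min, as a share of the starting material charged

- Overall: starting material + reagent -> target.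
- Constant volume, constant temperature.
- The analysis sees a species whether free or bound.
- "The second partner" is reagent.
- An order is taken over about fifteen percent of the charge, up and down.

**The rule.** While little target has been made, target at equal times stands in for the rate, so add the readings up to 9.0 min in each run. The south run over the south-east run gives 0.649 for a reagent ratio of 0.500, and the logarithms give 0.623. This is n, the apparent order in reagent: the logarithm of the rate ratio divided by the logarithm of the charge ratio. The east run over the south-east run gives a ratio of 0.710, so the order in starting material reads 0.494. Both are readings, and each point scatters by 0.007 M.

**Main step alone.** Take starting material + reagent -> target as the one process, first order in reagent. The south run's 0.119 M at 18 min, scaled by the charge ratio of 0.560, then puts the south-west run at 13.3% of its starting material.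

**Measured order.** Now raise that charge ratio to the power n instead. The share becomes 16.6%, more than the first figure. This stretches an order read at the start across the whole 18 min, so it is a rough figure.

**The rest.** The north-west run reads 0.187 M at 3.0 min from a charge of 0.250 M, so target is being consumed. I take the south reading at 18 min to carry such a loss already, so I leave the share unchanged and commit to 16.6%.

**The result.** The forecast gave 0.15 for the order in starting material, 0.6 for the order in reagent and 11% for the south-west share, holding that “Halving starting material therefore barely matters”, and its order in starting material is lower than my 0.494. The flask gives 0.44, 0.56 and 15.1%, in the same sequence.

    starting material + reagent → intermediate (0.3348 /M/min)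
    intermediate → target (0.4092 /min)
    2 starting material ⇌ idle substrate dimer, settled at all times (2.170 /M)
    target + reagent → side product (0.3744 /M/min)

**The gap.** Carried to the south run, the rule stretches the 10.9 min that the south-east run takes to reach a quarter of its charge by two to the power n, giving 16.8 min, but the south run takes 36.8 min, longer than that. The south-west share stands at 15.1% because of two processes acting together, the joining of starting material into idle substrate dimer and the loss of target with reagent to side product. Without the loss, the same south-west run gives 19.1%, and without the joining it gives 20.8%.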